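**Assumption:** the target SMILES has no stereocentres (Formosanatin D is achiral), so no enantiocontrol is needed; the one stereocentre in the route (compound 7, racemic) is destroyed in the next step.

## Retrosynthetic overview

1. The furan ring is closed last by intramolecular oxa-Michael addition–elimination of the B-ring 2'-OH onto C2 of a 2-(methylsulfonyl)isoflavone, triggered by global MOM removal.
2. The C3–C1' bond comes from a Suzuki–Miyaura coupling of a 3-iodo-2-(methylthio)pyranochromone (fragment A) with a chromenyl boronate (fragment B).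
3. Fragment A: the chroman ring is made first (phloroglucinol + 3-methylbut-2-enoic acid, acylation/oxa-Michael; 7-O-MOM; C=O removed), then the γ-pyrone by CS2/MeI and oxa-Michael addition–elimination through the single free phenol.
4. Fragment B: hydroquinone → 2,5-dibromo bis-MOM ether → phenol → propargyl ether → Claisen chromene → boronate.
5. Ring order: A-ring chroman → γ-pyrone; B-ring chromene (separately); furan last.

## Fragment A

**Step 1**
Reactants: 1 phloroglucinol; 2 3-methylbut-2-enoic acid
Product: 3, 5,7-dihydroxy-2,2-dimethylchroman-4-one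
Conditions: P2O5/MeSO3H (Eaton's reagent), 70 °C
Reagents that add atoms: none
Why: Friedel–Crafts acylation of C3-symmetric phloroglucinol followed by intramolecular oxa-Michael addition of the ortho OH to the β,β-dimethyl enone gives a single chromanone.

**Step 2**
Reactants: 3
Product: 4, 5-hydroxy-7-(methoxymethoxy)-2,2-dimethylchroman-4-one
Conditions: MOMCl (1.1 equiv), i-Pr2NEt, CH2Cl2, 0 °C → rt
Reagents that add atoms: chloromethyl methyl ether, COCCl
Why: Selective O-alkylation (MOM protection), because the 5-OH is hydrogen-bonded to C4=O and only the 7-OH reacts; this fixes which oxygen later becomes the pyrone oxygen.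

**Step 3**
Reactants: 4
Product: 5, 7-(methoxymethoxy)-2,2-dimethylchroman-5-ol
Conditions: ClCO2Et, Et3N, THF, 0 °C; then NaBH4, THF/H2O, 0 °C → rt
Reagents that add atoms: none
Why: Carbonate-assisted reductive deoxygenation of an o-hydroxyaryl ketone (ketone reduction, carbonate transfer and elimination to an o-quinone methide, then hydride reduction) gives ArCH2 and returns the free phenol without touching the MOM ether.

**Step 4**
Reactants: 5
Product: 6, 5-hydroxy-7-(methoxymethoxy)-2,2-dimethylchroman-6-carbaldehyde
Conditions: MgCl2, Et3N, (CH2O)n, MeCN, reflux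
Reagents that add atoms: paraformaldehyde (formaldehyde), C=O
Why: Casnati–Skattebøl magnesium-mediated formylation occurs only ortho to the free phenol, and C6 is the only open ortho position.

**Step 5**
Reactants: 6
Product: 7, 6-(1-hydroxyethyl)-7-(methoxymethoxy)-2,2-dimethylchroman-5-ol (racemic)
Conditions: MeMgBr (3 equiv), THF, 0 °C; NH4Cl (aq) quench
Reagents that add atoms: methylmagnesium bromide, C[Mg]Br
Why: Grignard addition to the salicylaldehyde; the first equivalent only deprotonates the phenol.

**Step 6**
Reactants: 7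
Product: 8, 1-[5-hydroxy-7-(methoxymethoxy)-2,2-dimethylchroman-6-yl]ethan-1-one
Conditions: activated MnO2, CH2Cl2, rt
Reagents that add atoms: none
Why: Chemoselective MnO2 oxidation of the benzylic alcohol gives the chelated o-hydroxyacetophenone.

**Step 7**
Reactants: 8
Product: 9, 5-(methoxymethoxy)-8,8-dimethyl-2-(methylsulfanyl)-9,10-dihydro-4H,8H-pyrano[2,3-f]chromen-4-one (angular pyranochromone)
Conditions: t-BuOK (3.3 equiv), CS2, THF, 0 °C; MeI (2.1 equiv), 0 °C → rt; then 60 °C
Reagents that add atoms: carbon disulfide, S=C=S; iodomethane, CI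
Why: Enolate dithiocarboxylation and double S-methylation give an α-oxoketene dithioacetal, and the only free phenoxide then closes the γ-pyrone by intramolecular oxa-Michael addition–elimination (6-endo, loss of MeS⁻), so the angular regiochemistry is unambiguous.

**Step 8**
Reactants: 9
Product: 10, 3-iodo-5-(methoxymethoxy)-8,8-dimethyl-2-(methylsulfanyl)-9,10-dihydro-4H,8H-pyrano[2,3-f]chromen-4-one
Conditions: NIS (1.1 equiv), MeCN, rt, dark
Reagents that add atoms: N-iodosuccinimide, O=C1CCC(=O)N1I
Why: Electrophilic iodination at C3, the α-carbon of a push–pull ketene O,S-acetal, which should be more nucleophilic than the carbonyl-deactivated, doubly flanked A-ring CH with no free phenol present.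

## Fragment B

**Step 9**
Reactants: 11 hydroquinone
Product: 12, 2,5-dibromobenzene-1,4-diol
Conditions: Br2 (2.05 equiv), AcOH, rt
Reagents that add atoms: bromine, BrBr
Why: Electrophilic aromatic bromination ortho to each OH; the 2,5-isomer is the main product and crystallises out.

**Step 10**
Reactants: 12
Product: 13, 1,4-dibromo-2,5-bis(methoxymethoxy)benzene
Conditions: NaH, MOMCl, DMF/THF, 0 °C → rt
Reagents that add atoms: chloromethyl methyl ether, COCCl
Why: Double Williamson-type MOM protection gives a base- and organolithium-stable, acid-labile ether.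

**Step 11**
Reactants: 13
Product: 14, 4-bromo-2,5-bis(methoxymethoxy)phenol
Conditions: n-BuLi (1.0 equiv), THF, −78 °C; B(OMe)3; then H2O2, NaOH (aq), 0 °C
Reagents that add atoms: hydrogen peroxide, OO
Why: Mono bromine–lithium exchange (aryllithium stabilised by the ortho OMOM), borylation and oxidative C–B to C–O conversion; symmetry of 13 means only one product is possible.

**Step 12**
Reactants: 14; 15 3-chloro-3-methylbut-1-yne
Product: 16, 1-bromo-2,5-bis(methoxymethoxy)-4-[(2-methylbut-3-yn-2-yl)oxy]benzene
Conditions: DBU, CuCl2·2H2O (cat.), MeCN, 0 °C → rt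
Reagents that add atoms: none
Why: Copper-catalysed O-propargylation of the phenol with the tertiary propargylic chloride.

**Step 13**
Reactants: 16
Product: 17, 6-bromo-5,8-bis(methoxymethoxy)-2,2-dimethyl-2H-chromene
Conditions: PhNEt2, 185 °C
Reagents that add atoms: none
Why: Aryl propargyl Claisen rearrangement, 1,5-H shift and oxa-6π electrocyclisation give the 2,2-dimethylchromene; the only free ortho carbon is the one that becomes C3' of the target.

**Step 14**
Reactants: 17
Product: 18, 2-[5,8-bis(methoxymethoxy)-2,2-dimethyl-2H-chromen-6-yl]-4,4,5,5-tetramethyl-1,3,2-dioxaborolane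
Conditions: n-BuLi, THF, −78 °C; then i-PrOBpin, −78 °C → rt
Reagents that add atoms: 2-isopropoxy-4,4,5,5-tetramethyl-1,3,2-dioxaborolane, CC(C)OB1OC(C)(C)C(C)(C)O1
Why: Bromine–lithium exchange and borate trapping; the chromene and MOM ethers are inert to n-BuLi at −78 °C.

## Fragment union and endgame

**Step 15**
Reactants: 10; 18
Product: 19, 3-[5,8-bis(methoxymethoxy)-2,2-dimethyl-2H-chromen-6-yl]-5-(methoxymethoxy)-8,8-dimethyl-2-(methylsulfanyl)-9,10-dihydro-4H,8H-pyrano[2,3-f]chromen-4-one
Conditions: Pd(OAc)2 (5 mol%), SPhos (10 mol%), K3PO4, toluene/H2O 10:1, 80 °C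
Reagents that add atoms: none
Why: Suzuki–Miyaura coupling at the C3–I bond; the C2–SMe bond is inert without a Cu(I) cofactor, and SPhos handles the ortho-substituted partners.

**Step 16**
Reactants: 19
Product: 20, the 2-(methylsulfonyl) analogue of 19
Conditions: (NH4)6Mo7O24·4H2O (10 mol%), 30% H2O2 (6 equiv), EtOH/THF, 0 °C → rt
Reagents that add atoms: hydrogen peroxide, OO
Why: Molybdate-catalysed peroxide oxidation takes the sulfide to the sulfone while leaving unfunctionalised alkenes and acetals alone, turning C2 into a strong Michael acceptor with a sulfinate leaving group.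

**Step 17**
Reactants: 20
Product: 21, Formosanatin D
Conditions: HCl (4 M in dioxane), i-PrOH/THF, 40 °C, Ar; then NaHCO3 (aq), rt
Reagents that add atoms: none
Why: Acidic cleavage of the three MOM ethers frees the 2'-OH, which closes the furan by intramolecular oxa-Michael addition to C2 and elimination of methanesulfinate (the same geometry as dibenzofuran-forming SNAr); the 5'-OH cannot reach C2, and the 5-OH and chromene are unaffected.

## Compound list

1 | phloroglucinol (benzene-1,3,5-triol) | Oc1cc(O)cc(O)c1 | starting material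
2 | 3-methylbut-2-enoic acid | CC(C)=CC(=O)O | starting material
3 | 5,7-dihydroxy-2,2-dimethylchroman-4-one | CC1(C)CC(=O)c2c(O)cc(O)cc2O1 | intermediate
4 | 5-hydroxy-7-(methoxymethoxy)-2,2-dimethylchroman-4-one | COCOc1cc(O)c2C(=O)CC(C)(C)Oc2c1 | intermediate
5 | 7-(methoxymethoxy)-2,2-dimethylchroman-5-ol | COCOc1cc(O)c2CCC(C)(C)Oc2c1 | intermediate
6 | 5-hydroxy-7-(methoxymethoxy)-2,2-dimethylchroman-6-carbaldehyde | COCOc1cc2OC(C)(C)CCc2c(O)c1C=O | intermediate
7 | 6-(1-hydroxyethyl)-7-(methoxymethoxy)-2,2-dimethylchroman-5-ol (racemic) | COCOc1cc2OC(C)(C)CCc2c(O)c1C(C)O | intermediate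
8 | 1-[5-hydroxy-7-(methoxymethoxy)-2,2-dimethylchroman-6-yl]ethan-1-one | COCOc1cc2OC(C)(C)CCc2c(O)c1C(C)=O | intermediate
9 | 5-(methoxymethoxy)-8,8-dimethyl-2-(methylsulfanyl)-9,10-dihydro-4H,8H-pyrano[2,3-f]chromen-4-one | COCOc1cc2OC(C)(C)CCc2c2oc(SC)cc(=O)c12 | intermediate
10 | 3-iodo-5-(methoxymethoxy)-8,8-dimethyl-2-(methylsulfanyl)-9,10-dihydro-4H,8H-pyrano[2,3-f]chromen-4-one | COCOc1cc2OC(C)(C)CCc2c2oc(SC)c(I)c(=O)c12 | intermediate
11 | hydroquinone | Oc1ccc(O)cc1 | starting material
12 | 2,5-dibromobenzene-1,4-diol | Oc1cc(Br)c(O)cc1Br | intermediate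
13 | 1,4-dibromo-2,5-bis(methoxymethoxy)benzene | COCOc1cc(Br)c(OCOC)cc1Br | intermediate
14 | 4-bromo-2,5-bis(methoxymethoxy)phenol | COCOc1cc(Br)c(OCOC)cc1O | intermediate
15 | 3-chloro-3-methylbut-1-yne | CC(C)(Cl)C#C | starting material
16 | 1-bromo-2,5-bis(methoxymethoxy)-4-[(2-methylbut-3-yn-2-yl)oxy]benzene | COCOc1cc(Br)c(OCOC)cc1OC(C)(C)C#C | intermediate
17 | 6-bromo-5,8-bis(methoxymethoxy)-2,2-dimethyl-2H-chromene | COCOc1cc(Br)c(OCOC)c2C=CC(C)(C)Oc12 | intermediate
18 | 2-[5,8-bis(methoxymethoxy)-2,2-dimethyl-2H-chromen-6-yl]-4,4,5,5-tetramethyl-1,3,2-dioxaborolane | COCOc1cc(B2OC(C)(C)C(C)(C)O2)c(OCOC)c2C=CC(C)(C)Oc12 | intermediate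
19 | 3-[5,8-bis(methoxymethoxy)-2,2-dimethyl-2H-chromen-6-yl]-5-(methoxymethoxy)-8,8-dimethyl-2-(methylsulfanyl)-9,10-dihydro-4H,8H-pyrano[2,3-f]chromen-4-one | COCOc1cc2OC(C)(C)CCc2c2oc(SC)c(-c3cc(OCOC)c4OC(C)(C)C=Cc4c3OCOC)c(=O)c12 | intermediate
20 | 3-[5,8-bis(methoxymethoxy)-2,2-dimethyl-2H-chromen-6-yl]-5-(methoxymethoxy)-8,8-dimethyl-2-(methylsulfonyl)-9,10-dihydro-4H,8H-pyrano[2,3-f]chromen-4-one | COCOc1cc2OC(C)(C)CCc2c2oc(S(C)(=O)=O)c(-c3cc(OCOC)c4OC(C)(C)C=Cc4c3OCOC)c(=O)c12 | intermediate
21 | Formosanatin D (achiral) | CC1(C)C=Cc2c(c(O)cc3c2oc2oc4c5c(cc(O)c4c(=O)c23)OC(C)(C)CC5)O1 | target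

## Summary

**Total steps:** 17
**Longest linear sequence:** 11 (steps 1–8, then 15–17); the fragment B branch is 6 steps (9–14).

**Three steps most likely to fail, with fallbacks**

1. **Step 16** (S-oxidation next to an electron-rich chromene; the sulfone may also solvolyse before step 17). Fallback: oxidise before the chromene is present. Convert 10 to the 3-iodo-2-(methylsulfonyl)chromone with mCPBA, then join it to the aryl stannane made from 17 by a base-free Stille coupling, and go straight to step 17.
2. **Step 8** (C3 versus A-ring iodination). Fallback: make the C3–aryl bond at the ketone stage. Pd-catalysed α-arylation of the O-TBS ether of 8 with bromide 17 gives a deoxybenzoin; after desilylation, CS2/MeI closes the pyrone directly to 19, with no iodination or Suzuki step.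
3. **Step 3** (the o-quinone methide may tautomerise to a chromene, or the chelated phenol may not form the carbonate). Fallback: avoid the ketone altogether. Take 2,4,6-trihydroxyacetophenone through 4-O-(1,1-dimethylpropargyl) ether formation and Claisen cyclisation (symmetrical, one chromene), hydrogenate (H2, Pd/C) to the chroman, then mono-MOM protect the less hindered 7-OH and separate isomers to reach 8.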